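**Strategy.** The pyrrolidinone ring is cut across C3–C4 and C5–N1, which reveals an N-benzyl malonamate (N1–C2–C3, with a removable ester on C3) and a two-carbon unit. Diphenyl(vinyl)sulfonium triflate supplies C4–C5 as a 1,2-dielectrophile equivalent: the malonate carbon adds to the vinyl terminus and the amide nitrogen then displaces diphenyl sulfide, so both bonds form in one base-mediated operation. The step exploits the 1,3-relationship of the acidic C3 (α to the C2 carbonyl) and N1 of the γ-lactam. The ester is then removed by Krapcho dealkoxycarbonylation. The catechol is unmasked and tribrominated last, where the free phenols make exhaustive bromination easy.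

Key step: step 2

Remark: the target is achiral. The only stereocentre on the route (C3 of compound 6) should form as a racemate and is removed in step 3.

**Step 1**
Reactants: 1 (3,4-dimethoxyphenyl)methanamine (3,4-dimethoxybenzylamine); 2 methyl 3-chloro-3-oxopropanoate (methyl malonyl chloride)
Product: 3 methyl 3-[(3,4-dimethoxybenzyl)amino]-3-oxopropanoate
Conditions: Et3N (1.2 equiv), CH2Cl2, 0 °C → rt
Reagents that add atoms: none
Why: N-acylation of a primary benzylic amine by an acid chloride (Schotten–Baumann-type amide formation) is fast at 0 °C and should leave the methyl ester untouched.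

**Step 2**
Reactants: 3 methyl 3-[(3,4-dimethoxybenzyl)amino]-3-oxopropanoate; 4 diphenyl(vinyl)sulfonium trifluoromethanesulfonate
Product: 6 rac-methyl 1-(3,4-dimethoxybenzyl)-2-oxopyrrolidine-3-carboxylate, via sulfonium triflate 5 (not isolated)
Conditions: DBU (2 equiv), CH2Cl2, 0 °C → rt
Reagents that add atoms: none
Why: DBU deprotonates the malonamate carbon of 3 (the future C3), which adds to the vinyl terminus of 4 to forge C3–C4 and give a sulfonium ylide; protonation of the ylide (by DBU-H+ or the nearby N–H) gives the γ-sulfonium salt 5, and the amidate nitrogen then displaces diphenyl sulfide from C5 to forge C5–N1. The closest known reaction type is the tandem Michael addition/intramolecular N-alkylation of malonyl amides with vinylsulfonium salts, a Michael-initiated ring closure. The lactam ring closes in a 5-exo-tet mode. The C3 stereocentre should arise without control as a racemate, which is harmless because step 3 turns C3 into a CH2 group. The step needs N-alkylation to win over 3-exo-tet C-alkylation (cyclopropane) and 5-exo-tet O-alkylation (cyclic imidate); the N–H of the Z-configured secondary amide lies syn to C3 and so places the amidate lone pair within reach of C5, the diphenylsulfonium leaving group makes this closure fast at room temperature, and the ester keeps C3 acidic enough for DBU so that no strong base is required.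

**Step 3**
Reactants: 6 rac-methyl 1-(3,4-dimethoxybenzyl)-2-oxopyrrolidine-3-carboxylate
Product: 7 1-(3,4-dimethoxybenzyl)pyrrolidin-2-one
Conditions: LiCl (3 equiv), H2O (2 equiv), DMSO, 150 °C
Reagents that add atoms: none
Why: Krapcho dealkoxycarbonylation: chloride attacks the ester methyl group (SN2), the β-amido carboxylate loses CO2 and water protonates the lactam enolate, which turns C3 into CH2 and removes the racemic stereocentre.

**Step 4**
Reactants: 7 1-(3,4-dimethoxybenzyl)pyrrolidin-2-one
Product: 8 1-(3,4-dihydroxybenzyl)pyrrolidin-2-one
Conditions: BBr3 (4 equiv), CH2Cl2, −78 °C → rt; then H2O, 0 °C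
Reagents that add atoms: none
Why: BBr3 cleavage of aryl methyl ethers (boron complexation, then SN2 attack of bromide on the methyl group) should free the catechol, while the tertiary lactam only binds boron reversibly and is released on aqueous work-up.

**Step 5**
Reactants: 8 1-(3,4-dihydroxybenzyl)pyrrolidin-2-one
Product: 9 1-(2,3,6-tribromo-4,5-dihydroxybenzyl)pyrrolidin-2-one
Conditions: Br2 (3.2 equiv), AcOH, rt, dark; then aq. Na2S2O4
Reagents that add atoms: bromine, BrBr
Why: Exhaustive electrophilic aromatic bromination (SEAr): the three free positions C2, C5 and C6 of the 3,4-dihydroxybenzyl ring are each ortho or para to a free phenolic OH, so three equivalents of bromine should substitute all of them without a Lewis acid, while the lactam and the N-acylated benzylic carbon are inert to Br2 in acetic acid in the dark.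

**Compound list**
1 | (3,4-dimethoxyphenyl)methanamine (3,4-dimethoxybenzylamine) | NCc1ccc(OC)c(OC)c1 | starting material
2 | methyl 3-chloro-3-oxopropanoate (methyl malonyl chloride) | COC(=O)CC(=O)Cl | starting material
3 | methyl 3-[(3,4-dimethoxybenzyl)amino]-3-oxopropanoate | COC(=O)CC(=O)NCc1ccc(OC)c(OC)c1 | intermediate
4 | diphenyl(vinyl)sulfonium trifluoromethanesulfonate | C=C[S+](c1ccccc1)c1ccccc1.[O-]S(=O)(=O)C(F)(F)F | starting material
5 | {3-[(3,4-dimethoxybenzyl)carbamoyl]-4-methoxy-4-oxobutyl}diphenylsulfonium trifluoromethanesulfonate (racemic, not isolated) | COC(=O)C(CC[S+](c1ccccc1)c1ccccc1)C(=O)NCc1ccc(OC)c(OC)c1.[O-]S(=O)(=O)C(F)(F)F | intermediate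
6 | rac-methyl 1-(3,4-dimethoxybenzyl)-2-oxopyrrolidine-3-carboxylate | COC(=O)C1CCN(Cc2ccc(OC)c(OC)c2)C1=O | intermediate
7 | 1-(3,4-dimethoxybenzyl)pyrrolidin-2-one | O=C1CCCN1Cc1ccc(OC)c(OC)c1 | intermediate
8 | 1-(3,4-dihydroxybenzyl)pyrrolidin-2-one | O=C1CCCN1Cc1ccc(O)c(O)c1 | intermediate
9 | 1-(2,3,6-tribromo-4,5-dihydroxybenzyl)pyrrolidin-2-one | O=C1CCCN1Cc1c(Br)c(O)c(O)c(Br)c1Br | target

**Step count.** Total: 5 steps. Longest linear sequence: 5 steps (1 → 3 → 6 → 7 → 8 → 9).

**Steps most likely to fail**

Step 2. After the conjugate addition, the ring may close through the malonate carbon (3-exo-tet, cyclopropane) or through oxygen instead of nitrogen, because an N-alkyl amidate is present at lower concentration than the enolate; double alkylation at C3 is a further possibility. The fallback gives up the annulation and builds the lactam by the classical acylation/N-alkylation sequence. It sets out from compound 1, which would be acylated with 4-chlorobutanoyl chloride (Et3N, CH2Cl2, 0 °C) to give 4-chloro-N-(3,4-dimethoxybenzyl)butanamide F1. Treatment of this amide with KOtBu in THF (0 °C → rt) should close the ring by intramolecular N-alkylation (5-exo-tet) and come back to the route at compound 7, so that compound 6 and step 3 are bypassed.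

Step 5. Bromine may oxidise the electron-rich catechol to an o-quinone, attack the ipso position C1 with loss of the benzylic side chain, or stall at the dibromide. The fallback moves the halogenation to the ether stage, where the ring cannot be oxidised to a quinone. It sets out from compound 7, which would be brominated with excess Br2 and iron powder in CH2Cl2 (rt → reflux, dark) to give 1-(2,3,6-tribromo-4,5-dimethoxybenzyl)pyrrolidin-2-one F2. Demethylation of this compound with BBr3 in CH2Cl2 (−78 °C → rt, then water) comes back to the route at compound 9, the target.

Step 3. The dealkoxycarbonylation may stay incomplete, or hydroxide formed at 150 °C may open the lactam. The fallback replaces nucleophilic dealkylation by hydrolysis and thermal decarboxylation. It sets out from compound 6, which would be saponified with LiOH in THF/H2O (0 °C → rt) and acidified to give 1-(3,4-dimethoxybenzyl)-2-oxopyrrolidine-3-carboxylic acid F3. Heating this β-amido acid in toluene at reflux should expel CO2 through a cyclic six-membered transition state and come back to the route at compound 7.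

**Further compounds**
F1 | step 2 | 4-chloro-N-(3,4-dimethoxybenzyl)butanamide | O=C(CCCCl)NCc1ccc(OC)c(OC)c1
F2 | step 5 | 1-(2,3,6-tribromo-4,5-dimethoxybenzyl)pyrrolidin-2-one | O=C1CCCN1Cc1c(Br)c(OC)c(OC)c(Br)c1Br
F3 | step 3 | 1-(3,4-dimethoxybenzyl)-2-oxopyrrolidine-3-carboxylic acid | O=C(O)C1CCN(Cc2ccc(OC)c(OC)c2)C1=O
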